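**Plan**

- Numbering used throughout: bicyclo[3.3.1]nonane with C1 the bridgehead next to quaternary C8, C2–C4 the diketone bridge (aroyl on C3), C5 the second bridgehead, C6 the CH2, C7 the prenylated CH, C9 the bridge ketone; ring A = C1, C5–C9; ring B = C1–C5, C9; prenyl = 3-methylbut-2-en-1-yl, homoprenyl = 4-methylpent-3-en-1-yl.
- Enabling feature: C4 of ring B is at once the β-terminus of the C2=O/C3=C4 enone and the carbon that carries the enol oxygen. Disconnecting C4–C5 therefore leaves a 3-ethoxypropynoyl arm on C1 opposite a C5=C9 silyl enol ether of ring A.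
- Cuts, in retrosynthetic order: C3–aroyl; C4–C5 (ring B); C2–C3 (acetylide to a C1 aldehyde); C5–prenyl; C1–C2 and the CH2–CH bond of the C1 prenyl group (alkenylcopper addition to a C1 methylene ketone, then aldol with formaldehyde); C8–homoprenyl; C8–methyl; ring A (Michael addition, aldol condensation).
- Forward: ring A is made first, C8 and then C1 are made quaternary on it, the C2–C4 arm and the C5 prenyl group are attached, ring B is closed by gold catalysis, and the aroyl group goes on last.
- Stereochemistry: C7 from an enamine-catalysed Michael addition; C8 (homoprenyl anti to the C7 prenyl) and C1 (C2 anti to the axial C8 methyl) by substrate control on the ring A half-chair; C5 relayed from C1 through the tether in the ring closure.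

Key step: step 13

Remark: the target is written as its C2-keto/C4-enol tautomer, which equilibrates freely with the C4-keto/C2-enol form, so the route aims at the triketone as one compound; 5-methylhex-4-enal is taken as a catalogue aldehyde.

Step 1
Reactants: 1 5-methylhex-4-enal; 2 but-3-en-2-one
Product: 3 (S)-2-prenyl-5-oxohexanal
Conditions: (S)-2-(methoxydiphenylmethyl)pyrrolidine (5 mol%), ethyl 3,4-dihydroxybenzoate (20 mol%), neat, 4 °C
Reagents that add atoms: none
Why: Enamine-catalysed asymmetric Michael addition of an aldehyde to a vinyl ketone, in which the diphenylmethoxymethyl group of the (S)-pyrrolidine shields one face of the anti-enamine so that the enone should add to the open face and set the future C7 as (S).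

Step 2
Reactants: 3 (S)-2-prenyl-5-oxohexanal
Product: 4 (S)-4-prenylcyclohex-2-en-1-one
Conditions: LiOH (0.2 equiv), i-PrOH, rt
Reagents that add atoms: none
Why: Intramolecular aldol condensation in which only the methyl ketone enolate can reach the aldehyde through a six-membered transition state, run with a mild base so that the stereocentre (α in the aldehyde, γ in the enone) should be kept.

Step 3
Reactants: 4 (S)-4-prenylcyclohex-2-en-1-one
Product: 5 trimethylsilyl enol ether of trans-3-methyl-4-prenylcyclohexanone
Conditions: MeMgBr, CuBr·SMe2 (10 mol%), Me3SiCl, THF, −78 °C; Et3N, aq. NaHCO3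
Reagents that add atoms: methylmagnesium bromide, C[Mg]Br; chlorotrimethylsilane, C[Si](C)(C)Cl
Why: Copper-catalysed conjugate addition of a Grignard reagent with in situ O-silylation, the methyl group entering anti to the C7 prenyl group (a centre erased in step 4) and the enol ether being fixed between C1 and C9.

Step 4
Reactants: 5 trimethylsilyl enol ether of trans-3-methyl-4-prenylcyclohexanone
Product: 6 (S)-3-methyl-4-prenylcyclohex-2-en-1-one
Conditions: Pd(OAc)2 (1.05 equiv), MeCN, rt
Reagents that add atoms: none
Why: Saegusa–Ito oxidation, in which the palladium enolate bound at C1 can only lose the hydride on C8 and so returns the enone with the methyl group on C8, giving zerovalent palladium and leaving C7 untouched.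

Step 5
Reactants: 6 (S)-3-methyl-4-prenylcyclohex-2-en-1-one; 7 5-bromo-2-methylpent-2-ene
Product: 9 trimethylsilyl enol ether of 3-homoprenyl-3-methyl-4-prenylcyclohexanone, via (4-methylpent-3-en-1-yl)magnesium bromide 8 (not isolated)
Conditions: 7, Mg, THF, 40 °C; then 6, CuBr·SMe2 (20 mol%), Me3SiCl, DMPU, THF, −78 → −30 °C; Et3N, aq. NaHCO3
Reagents that add atoms: chlorotrimethylsilane, C[Si](C)(C)Cl
Why: Chlorosilane-accelerated copper-catalysed 1,4-addition of a Grignard reagent to a β,β-disubstituted enone, the homoprenyl group adding to the half-chair anti to the neighbouring C7 prenyl group so that quaternary C8 is set as (S) with its methyl group cis to that prenyl group.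

Step 6
Reactants: 9 trimethylsilyl enol ether of 3-homoprenyl-3-methyl-4-prenylcyclohexanone
Product: 12 (3S,4S)-3-homoprenyl-3-methyl-2-methylidene-4-prenylcyclohexan-1-one, via Mannich base 10 (not isolated), via ammonium iodide 11 (not isolated)
Conditions: CH2=NMe2+ I−, CH2Cl2, rt; aq. NaHCO3 wash; MeI, Et2O, rt; saturated aq. NaHCO3, CH2Cl2, rt
Reagents that add atoms: N,N-dimethylmethyleneiminium iodide, C=[N+](C)C.[I-]
Why: Mannich reaction of the regiodefined silyl enol ether at C1, followed by N-methylation and E1cB loss of trimethylamine, gives the C1 methylene ketone without any chance of reaction at C5 and leaves no new stereocentre.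

Step 7
Reactants: 12 (3S,4S)-3-homoprenyl-3-methyl-2-methylidene-4-prenylcyclohexan-1-one
Product: 14 (2R,3S,4S)-3-homoprenyl-2-(hydroxymethyl)-3-methyl-2,4-diprenylcyclohexan-1-one, via bromomagnesium enolate 13 (not isolated)
Conditions: Me2C=CHMgBr, CuBr·SMe2 (10 mol%), THF, −78 °C; then monomeric HCHO in THF (from cracked paraformaldehyde), −78 → −40 °C; aq. NH4Cl
Reagents that add atoms: (2-methylprop-1-en-1-yl)magnesium bromide, CC(C)=C[Mg]Br; formaldehyde, C=O
Why: Copper-catalysed conjugate addition of the alkenyl Grignard reagent to the exocyclic enone turns the methylene group into the C1 prenyl group and gives the tetrasubstituted C1=C9 enolate regiospecifically, and its aldol reaction with formaldehyde should take the axial path on the face anti to the axial C8 methyl group (and to the C7 prenyl group), which puts the future C2 cis to the C8 homoprenyl group, (R) at C1.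

Step 8
Reactants: 14 (2R,3S,4S)-3-homoprenyl-2-(hydroxymethyl)-3-methyl-2,4-diprenylcyclohexan-1-one
Product: 15 (1R,2S,3S)-2-homoprenyl-2-methyl-6-oxo-1,3-diprenylcyclohexane-1-carbaldehyde
Conditions: Dess–Martin periodinane, pyridine, CH2Cl2, 0 °C → rt
Reagents that add atoms: none
Why: Buffered hypervalent-iodine oxidation of a primary neopentyl alcohol to the aldehyde, which spares the trisubstituted olefins and gives a keto aldehyde that has no hydrogen on C1 and so cannot epimerise.

Step 9
Reactants: 15 (1R,2S,3S)-2-homoprenyl-2-methyl-6-oxo-1,3-diprenylcyclohexane-1-carbaldehyde; 16 ethoxyacetylene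
Product: 19 (2R,3S,4S)-2-[3-ethoxy-1-(trimethylsilyloxy)prop-2-yn-1-yl]-3-homoprenyl-3-methyl-2,4-diprenylcyclohexan-1-one (both carbinol epimers), via lithium ethoxyacetylide 17 (not isolated), via lithium alkoxide 18 (not isolated)
Conditions: 16, n-BuLi, THF, −78 °C; then 15, −78 °C; then Me3SiCl, −78 → −20 °C; aq. NaHCO3
Reagents that add atoms: chlorotrimethylsilane, C[Si](C)(C)Cl
Why: 1,2-Addition of a lithium acetylide to the aldehyde, which is far more electrophilic than the C9 ketone next to quaternary C1, with the alkoxide capped in the same flask as its silyl ether before it can fragment by retro-aldol reaction; the carbinol centre forms as a mixture that step 12 removes.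

Step 10
Reactants: 19 the silyl-protected ethoxypropargyl ketone
Product: 21 C5-prenylated ketone (19 with a further prenyl group on C5; epimers at C5 and at the carbinol carbon), via lithium enolate 20 (not isolated)
Conditions: LiN(i-Pr)2, THF, −78 °C; then 1-bromo-3-methylbut-2-ene, −78 → −30 °C
Reagents that add atoms: 1-bromo-3-methylbut-2-ene, CC(C)=CCBr
Why: Kinetic enolate alkylation with an allylic bromide, regiochemically unambiguous because C1 is quaternary and C5 is the only enolisable position; the C5 centre need not be controlled since it becomes trigonal in step 11.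

Step 11
Reactants: 21 C5-prenylated ketone
Product: 24 ring A tert-butyldimethylsilyl enol ether (C5=C9) with a 3-ethoxy-1-hydroxyprop-2-yn-1-yl group on C1 (carbinol epimers), via potassium enolate 22 (not isolated), via bis-silyl ether 23 (not isolated)
Conditions: KN(SiMe3)2 (1.4 equiv), THF, −78 → −20 °C; t-BuMe2SiOTf (1.3 equiv), −78 °C; then Et3N, MeOH, K2CO3, 0 °C
Reagents that add atoms: tert-butyldimethylsilyl trifluoromethanesulfonate, CC(C)(C)[Si](C)(C)OS(=O)(=O)C(F)(F)F
Why: Enolisation can only occur toward C5, O-silylation of the potassium enolate with the silyl triflate gives the tetrasubstituted C5=C9 enol ether, and basic methanolysis then removes only the far more labile trimethylsilyl ether.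

Step 12
Reactants: 24 ring A silyl enol ether with the ethoxypropargyl alcohol on C1
Product: 25 ring A silyl enol ether with a 3-ethoxypropynoyl group on C1
Conditions: activated MnO2 (20 equiv), CH2Cl2, rt
Reagents that add atoms: none
Why: Neutral heterogeneous oxidation of a propargylic alcohol to the ynone, chosen because the 3-ethoxypropargyl alcohol would undergo Meyer–Schuster rearrangement under acid and the silyl enol ether would not survive electrophilic oxidants.

Step 13
Reactants: 25 ring A silyl enol ether with a 3-ethoxypropynoyl group on C1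
Product: 26 (1R,5S,7R,8S)-4-ethoxy-8-homoprenyl-8-methyl-1,5,7-triprenylbicyclo[3.3.1]non-3-ene-2,9-dione
Conditions: [(t-Bu)2(2-biphenylyl)PAu(NCMe)]SbF6 (5 mol%), acetone containing H2O (1.5 equiv), 0.02 M, 0 °C → rt
Reagents that add atoms: none
Why: Proposed new method: the cationic monovalent gold centre binds the C3≡C4 triple bond and sharpens the polarisation already imposed by the C2 carbonyl and the ethoxy oxygen, so that C4 acts as a ketene-oxonium-type electrophile; C5 of the silyl enol ether adds to it anti to gold, the silyloxocarbenium ion at C9 passes its silyl group to water, and the proton released cleaves the C3–Au bond and frees the catalyst; the closest known reaction type is the monovalent-gold-catalysed carbocyclisation of cyclic silyl enol ethers onto tethered alkynes and terminal ynones to bicyclo[3.3.1]nonenones, in which a 3-alkoxy ynone has not yet served as acceptor. Ring B is closed in the 6-endo-dig mode by formation of the C4–C5 bond. The new quaternary stereocentre C5 is dictated by C1, because the three-carbon arm anchored on C1 can bridge to C5 only across the ring face on which it stands. The step needs 6-endo instead of 5-exo attack, carbon instead of oxygen attack of the enol ether, and the enol ether instead of a prenyl olefin as nucleophile: the first follows from the matched polarisation of the alkyne (C4 lies β to the C2 carbonyl and carries the ethoxy group) and from the bulky biaryl phosphine, the second from the tert-butyldimethylsilyl group on oxygen, the third from the much higher nucleophilicity of the enol ether. A linear sp carbon is also the least demanding electrophile for fully substituted C5, and the product appears with the C2 ketone and C4 enol ether that ring B needs, under conditions free of any base that could cut the C1–C2 bond by retro-Claisen cleavage.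

Step 14
Reactants: 27 3-hydroxybenzoic acid
Product: 28 tert-butyldimethylsilyl 3-[(tert-butyldimethylsilyl)oxy]benzoate
Conditions: t-BuMe2SiCl (2.3 equiv), imidazole (5 equiv), DMF, rt
Reagents that add atoms: tert-butyl(chloro)dimethylsilane, CC(C)(C)[Si](C)(C)Cl
Why: Imidazole-promoted silylation of both the phenol and the carboxylic acid, a standard double protection that needs no selectivity.

Step 15
Reactants: 28 tert-butyldimethylsilyl 3-[(tert-butyldimethylsilyl)oxy]benzoate
Product: 29 3-[(tert-butyldimethylsilyl)oxy]benzoyl chloride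
Conditions: (COCl)2, DMF (cat.), CH2Cl2, 0 °C → rt
Reagents that add atoms: oxalyl chloride, O=C(Cl)C(Cl)=O
Why: Direct conversion of a silyl ester into the acid chloride by Vilsmeier-type activation with oxalyl chloride and catalytic DMF, which runs without free acid and so spares the aryl silyl ether.

Step 16
Reactants: 26 bicyclic ethyl vinylogous ester; 29 3-[(tert-butyldimethylsilyl)oxy]benzoyl chloride
Product: 31 (1S,5S,7R,8S)-3-{3-[(tert-butyldimethylsilyl)oxy]benzoyl}-4-ethoxy-8-homoprenyl-8-methyl-1,5,7-triprenylbicyclo[3.3.1]non-3-ene-2,9-dione, via C3-lithio species 30 (not isolated)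
Conditions: lithium 2,2,6,6-tetramethylpiperidide (1.5 equiv, from the amine and n-BuLi), THF, −78 °C; then 29, −78 → −40 °C
Reagents that add atoms: none
Why: Vinylic deprotonation at C3, the only acidic C–H left because both bridgeheads are quaternary, gives an α-lithiated vinylogous ester that is C-acylated by the aroyl chloride, the established way of placing the C3 acyl group on bicyclo[3.3.1]nonane vinylogous esters of this family.

Step 17
Reactants: 31 C3-aroylated ethyl vinylogous ester
Product: 32 (1S,5S,7R,8S)-4-hydroxy-3-(3-hydroxybenzoyl)-8-homoprenyl-8-methyl-1,5,7-triprenylbicyclo[3.3.1]non-3-ene-2,9-dione (target)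
Conditions: LiOH (10 equiv), 1,4-dioxane–H2O, 90 °C; then 1 M HCl
Reagents that add atoms: lithium hydroxide, [Li+].[OH-]
Why: Addition–elimination of hydroxide at C4 of the doubly activated enol ether releases ethanol and the stabilised triketone enolate (which resists retro-Claisen cleavage), the aryl silyl ether is saponified in the same operation, and acidification gives the target with no stereocentre touched.

**Compound list**

1 | 5-methylhex-4-enal | CC(C)=CCCC=O | starting material
2 | but-3-en-2-one | CC(=O)C=C | starting material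
3 | (S)-2-(3-methylbut-2-en-1-yl)-5-oxohexanal | O=C[C@H](CC=C(C)C)CCC(C)=O | intermediate
4 | (S)-4-(3-methylbut-2-en-1-yl)cyclohex-2-en-1-one | O=C1CC[C@@H](CC=C(C)C)C=C1 | intermediate
5 | trimethyl{[(3S,4S)-3-methyl-4-(3-methylbut-2-en-1-yl)cyclohex-1-en-1-yl]oxy}silane (methyl trans to prenyl) | C[C@@H]1C=C(O[Si](C)(C)C)CC[C@H]1CC=C(C)C | intermediate
6 | (S)-3-methyl-4-(3-methylbut-2-en-1-yl)cyclohex-2-en-1-one | CC1=CC(=O)CC[C@H]1CC=C(C)C | intermediate
7 | 5-bromo-2-methylpent-2-ene | CC(C)=CCCBr | starting material
8 | (4-methylpent-3-en-1-yl)magnesium bromide | CC(C)=CCC[Mg]Br | intermediate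
9 | trimethyl{[(3S,4S)-3-methyl-4-(3-methylbut-2-en-1-yl)-3-(4-methylpent-3-en-1-yl)cyclohex-1-en-1-yl]oxy}silane (homoprenyl trans to prenyl) | CC(C)=CCC[C@]1(C)C=C(O[Si](C)(C)C)CC[C@H]1CC=C(C)C | intermediate
10 | (2R,3S,4S)-2-[(dimethylamino)methyl]-3-methyl-4-(3-methylbut-2-en-1-yl)-3-(4-methylpent-3-en-1-yl)cyclohexan-1-one (C2 as expected; erased in the same step) | CC(C)=CCC[C@@]1(C)[C@H](CC=C(C)C)CCC(=O)[C@H]1CN(C)C | intermediate
11 | N-methyl quaternary ammonium iodide of 10 | CC(C)=CCC[C@@]1(C)[C@H](CC=C(C)C)CCC(=O)[C@H]1C[N+](C)(C)C.[I-] | intermediate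
12 | (3S,4S)-3-methyl-2-methylidene-4-(3-methylbut-2-en-1-yl)-3-(4-methylpent-3-en-1-yl)cyclohexan-1-one | CC(C)=CCC[C@@]1(C)[C@H](CC=C(C)C)CCC(=O)C1=C | intermediate
13 | bromomagnesium (3S,4S)-3-methyl-2,4-bis(3-methylbut-2-en-1-yl)-3-(4-methylpent-3-en-1-yl)cyclohex-1-en-1-olate | CC(C)=CCC[C@@]1(C)[C@H](CC=C(C)C)CCC(O[Mg]Br)=C1CC=C(C)C | intermediate
14 | (2R,3S,4S)-2-(hydroxymethyl)-3-methyl-2,4-bis(3-methylbut-2-en-1-yl)-3-(4-methylpent-3-en-1-yl)cyclohexan-1-one | CC(C)=CCC[C@@]1(C)[C@H](CC=C(C)C)CCC(=O)[C@@]1(CC=C(C)C)CO | intermediate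
15 | (1R,2S,3S)-2-methyl-1,3-bis(3-methylbut-2-en-1-yl)-2-(4-methylpent-3-en-1-yl)-6-oxocyclohexane-1-carbaldehyde | CC(C)=CCC[C@@]1(C)[C@H](CC=C(C)C)CCC(=O)[C@@]1(CC=C(C)C)C=O | intermediate
16 | ethoxyacetylene | CCOC#C | starting material
17 | lithium ethoxyacetylide | CCOC#C[Li] | intermediate
18 | lithium alkoxide from addition of 17 to the aldehyde of 15 (carbinol epimers) | CC(C)=CCC[C@@]1(C)[C@H](CC=C(C)C)CCC(=O)[C@@]1(CC=C(C)C)C(O[Li])C#COCC | intermediate
19 | (2R,3S,4S)-2-[3-ethoxy-1-(trimethylsilyloxy)prop-2-yn-1-yl]-3-methyl-2,4-bis(3-methylbut-2-en-1-yl)-3-(4-methylpent-3-en-1-yl)cyclohexan-1-one (carbinol epimers) | CC(C)=CCC[C@@]1(C)[C@H](CC=C(C)C)CCC(=O)[C@@]1(CC=C(C)C)C(O[Si](C)(C)C)C#COCC | intermediate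
20 | lithium C5=C9 enolate of 19 | CC(C)=CCC[C@@]1(C)[C@H](CC=C(C)C)CC=C(O[Li])[C@@]1(CC=C(C)C)C(O[Si](C)(C)C)C#COCC | intermediate
21 | 19 with a further 3-methylbut-2-en-1-yl group on C5 (C1, C7, C8 as in 19; epimers at C5 and at the carbinol carbon) | CC(C)=CCC[C@@]1(C)[C@H](CC=C(C)C)CC(CC=C(C)C)C(=O)[C@@]1(CC=C(C)C)C(O[Si](C)(C)C)C#COCC | intermediate
22 | potassium C5=C9 enolate of 21 | CC(C)=CCC[C@@]1(C)[C@H](CC=C(C)C)CC(CC=C(C)C)=C(O[K])[C@@]1(CC=C(C)C)C(O[Si](C)(C)C)C#COCC | intermediate
23 | tert-butyldimethylsilyl C5=C9 enol ether of 21, trimethylsilyl ether still in place | CC(C)=CCC[C@@]1(C)[C@H](CC=C(C)C)CC(CC=C(C)C)=C(O[Si](C)(C)C(C)(C)C)[C@@]1(CC=C(C)C)C(O[Si](C)(C)C)C#COCC | intermediate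
24 | ring A tert-butyldimethylsilyl enol ether (C5=C9) with prenyl on C1, C5 and C7, methyl and homoprenyl on C8 and a 3-ethoxy-1-hydroxyprop-2-yn-1-yl group on C1 (C1, C7, C8 as in 15; carbinol epimers) | CC(C)=CCC[C@@]1(C)[C@H](CC=C(C)C)CC(CC=C(C)C)=C(O[Si](C)(C)C(C)(C)C)[C@@]1(CC=C(C)C)C(O)C#COCC | intermediate
25 | the same ring A silyl enol ether with a 3-ethoxypropynoyl group on C1 | CC(C)=CCC[C@@]1(C)[C@H](CC=C(C)C)CC(CC=C(C)C)=C(O[Si](C)(C)C(C)(C)C)[C@@]1(CC=C(C)C)C(=O)C#COCC | intermediate
26 | (1R,5S,7R,8S)-4-ethoxy-8-methyl-1,5,7-tris(3-methylbut-2-en-1-yl)-8-(4-methylpent-3-en-1-yl)bicyclo[3.3.1]non-3-ene-2,9-dione | CC(C)=CCC[C@@]1(C)[C@H](CC=C(C)C)C[C@]2(CC=C(C)C)C(=O)[C@@]1(CC=C(C)C)C(=O)C=C2OCC | intermediate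
27 | 3-hydroxybenzoic acid | O=C(O)c1cccc(O)c1 | starting material
28 | tert-butyldimethylsilyl 3-[(tert-butyldimethylsilyl)oxy]benzoate | CC(C)(C)[Si](C)(C)OC(=O)c1cccc(O[Si](C)(C)C(C)(C)C)c1 | intermediate
29 | 3-[(tert-butyldimethylsilyl)oxy]benzoyl chloride | CC(C)(C)[Si](C)(C)Oc1cccc(c1)C(Cl)=O | intermediate
30 | C3-lithio derivative of 26 | CC(C)=CCC[C@@]1(C)[C@H](CC=C(C)C)C[C@]2(CC=C(C)C)C(=O)[C@@]1(CC=C(C)C)C(=O)C([Li])=C2OCC | intermediate
31 | (1S,5S,7R,8S)-3-{3-[(tert-butyldimethylsilyl)oxy]benzoyl}-4-ethoxy-8-methyl-1,5,7-tris(3-methylbut-2-en-1-yl)-8-(4-methylpent-3-en-1-yl)bicyclo[3.3.1]non-3-ene-2,9-dione (the C1 descriptor changes from R to S by priority only) | CC(C)=CCC[C@@]1(C)[C@H](CC=C(C)C)C[C@]2(CC=C(C)C)C(=O)[C@@]1(CC=C(C)C)C(=O)C(C(=O)c1cccc(O[Si](C)(C)C(C)(C)C)c1)=C2OCC | intermediate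
32 | (1S,5S,7R,8S)-4-hydroxy-3-(3-hydroxybenzoyl)-8-methyl-1,5,7-tris(3-methylbut-2-en-1-yl)-8-(4-methylpent-3-en-1-yl)bicyclo[3.3.1]non-3-ene-2,9-dione (CNP0406274.2) | CC(C)=CCC[C@@]1(C)[C@H](CC=C(C)C)C[C@]2(CC=C(C)C)C(=O)[C@@]1(CC=C(C)C)C(=O)C(C(=O)c1cccc(O)c1)=C2O | target

**Step count**

Total step count: 17. Longest linear sequence: 15 steps (steps 1–13, 16 and 17); steps 14 and 15 make the acid chloride.

**Steps most likely to fail**

Step 13. The ynol ether may be consumed by gold-promoted addition of the water needed for turnover. The enol ether may also close through oxygen, the C1 prenyl olefin may capture the activated alkyne, or crowding at fully substituted C5 may stop the closure. The fallback gives up the preformed C1 arm and builds ring B by known acylation chemistry. From 12, the conjugate addition of step 7 is quenched with Me3SiCl instead of formaldehyde to give the C1-prenylated trimethylsilyl enol ether F1. Effenberger cyclisation with malonyl dichloride, followed by aqueous KOH with a phase-transfer salt, acylates C1 anti to the C7 prenyl group and then C5. This forms C1–C2 and C4–C5 in one operation and gives the bicyclic 2,4,9-trione without a C5 substituent F2. Triethyl orthoformate with catalytic p-toluenesulfonic acid in ethanol gives the C4 ethyl enol ether F3 together with the C2 ethyl enol ether regioisomer F4, which is returned to F2 by aqueous acid. Bridgehead lithiation of F3 with LiN(i-Pr)2 and trapping with prenyl bromide installs the C5 prenyl group and gives 26, where the route is rejoined.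

Step 7. The crowded tetrasubstituted enolate may be protonated or may give formaldehyde back by retro-aldol reaction before the product is secured, and facial selectivity at C1 may fall short of the half-chair model. The fallback replaces the reversible aldol by an irreversible Lewis-acid alkylation at the aldehyde oxidation level. From 12, the same conjugate addition is run with Et3SiCl present to give the triethylsilyl enol ether F5. Trimethyl orthoformate with catalytic Me3SiOTf in CH2Cl2 at −78 °C (Mukaiyama-type attack on a dimethoxycarbenium ion, on the same face) gives the keto dimethyl acetal F6. Pyridinium p-toluenesulfonate in wet acetone unmasks the aldehyde and delivers 15, so steps 7 and 8 are both replaced.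

Step 9. The β-keto alkoxide 18 may fragment by retro-aldol reaction before it is silylated, or the acetylide may attack the C9 ketone. The fallback masks C9 before the C2–C3 bond is made. From 14, Me3SiCl and imidazole give the trimethylsilyl ether F7. LiN(i-Pr)2 followed by prenyl bromide gives the C5-prenylated ketone F8. KN(SiMe3)2 and t-BuMe2SiOTf give the bis-silyl compound F9, and K2CO3 in methanol removes its trimethylsilyl ether to leave the primary alcohol with the C5=C9 silyl enol ether F10. Buffered Dess–Martin oxidation gives the enol ether aldehyde F11. Lithium ethoxyacetylide then adds to the only carbonyl group present, and a cold acetic acid quench gives 24, where the route is rejoined.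

**Further compounds**

F1 | step 13 | C1-prenylated trimethylsilyl enol ether (C1=C9) of ring A | CC(C)=CCC[C@@]1(C)[C@H](CC=C(C)C)CCC(O[Si](C)(C)C)=C1CC=C(C)C
F2 | step 13 | bicyclic 2,4,9-trione with hydrogen on C5 | CC(C)=CCC[C@@]1(C)[C@H](CC=C(C)C)C[C@@H]2C(=O)[C@@]1(CC=C(C)C)C(=O)CC2=O
F3 | step 13 | C4 ethyl enol ether of F2 | CC(C)=CCC[C@@]1(C)[C@H](CC=C(C)C)C[C@@H]2C(=O)[C@@]1(CC=C(C)C)C(=O)C=C2OCC
F4 | step 13 | C2 ethyl enol ether of F2 | CC(C)=CCC[C@@]1(C)[C@H](CC=C(C)C)C[C@@H]2C(=O)[C@@]1(CC=C(C)C)C(OCC)=CC2=O
F5 | step 7 | C1-prenylated triethylsilyl enol ether (C1=C9) of ring A | CC(C)=CCC[C@@]1(C)[C@H](CC=C(C)C)CCC(O[Si](CC)(CC)CC)=C1CC=C(C)C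
F6 | step 7 | dimethyl acetal of 15 | CC(C)=CCC[C@@]1(C)[C@H](CC=C(C)C)CCC(=O)[C@@]1(CC=C(C)C)C(OC)OC
F7 | step 9 | trimethylsilyl ether of 14 | CC(C)=CCC[C@@]1(C)[C@H](CC=C(C)C)CCC(=O)[C@@]1(CC=C(C)C)CO[Si](C)(C)C
F8 | step 9 | C5-prenylated F7 (C5 epimers) | CC(C)=CCC[C@@]1(C)[C@H](CC=C(C)C)CC(CC=C(C)C)C(=O)[C@@]1(CC=C(C)C)CO[Si](C)(C)C
F9 | step 9 | tert-butyldimethylsilyl C5=C9 enol ether of F8 | CC(C)=CCC[C@@]1(C)[C@H](CC=C(C)C)CC(CC=C(C)C)=C(O[Si](C)(C)C(C)(C)C)[C@@]1(CC=C(C)C)CO[Si](C)(C)C
F10 | step 9 | primary alcohol from F9 | CC(C)=CCC[C@@]1(C)[C@H](CC=C(C)C)CC(CC=C(C)C)=C(O[Si](C)(C)C(C)(C)C)[C@@]1(CC=C(C)C)CO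
F11 | step 9 | C1 aldehyde with the C5=C9 silyl enol ether | CC(C)=CCC[C@@]1(C)[C@H](CC=C(C)C)CC(CC=C(C)C)=C(O[Si](C)(C)C(C)(C)C)[C@@]1(CC=C(C)C)C=O
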